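(The earlier runs and the new flask come from a simulation for an exercise, noise included.)

Count the enzyme's time.

| setting | theta | gamma | flask |
|---|---|---|---|
| starting material | 32 mM | 16 mM | 32 mM |
| second substrate | 35.2 mM | 35.2 mM | 35.2 mM |
| free enzyme | 18 µM | 18 µM | 18 µM |
| remark | the very flask that is asked about, followed so far | run made earlier |  |

| run | time / h | target / % | starting material / % |
|---|---|---|---|
| theta | 3.00 | 7 | 93 |
| theta | 10.0 | 19 | 84 |
| theta | 15.0 | 26 | 75 |
| theta | 25.0 | 31 | 65 |
| theta | 40.0 | 42 | 57 |
| gamma | 6.00 | 25 | 80 |
| gamma | 12.0 | 38 | 61 |
| gamma | 15.0 | 42 | 58 |
| gamma | 25.0 | 54 | 46 |
| gamma | 30.0 | 58 | 43 |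

(scatter of a reading: 1.5 percentage points)

- no earlier run changes the charge of second substrate; that part of a forecast is a guess

- apparent order in second substrate when 10 % of the starting material are converted (percent change of the rate of making target for one percent more second substrate charged)

I start with theta. The starting material is the limiting reagent, with a charge smaller than that of the second substrate. The enzyme is just 0.0562 % of the starting material, so after the first instants I freeze its forms in a quasi-steady state and watch one quantity: the turnover time, the time one enzyme takes for one round, which is the enzyme charged divided by the rate of making target.

Around 10 % conversion, the readings of theta at 3.00 h and 10.0 h give 0.549 mM h⁻¹, so the turnover time reads 1.97 min, with the scatter of those readings. If that time is one part that stretches as 1/[second substrate] plus one part that does not, the apparent order is the stretching share.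

By the end of theta, between 25.0 h and 40.0 h, the rate is down to 0.235 mM h⁻¹, slower than before, although 57 % of the starting material stands.

The mean rates up to the first readings of theta and gamma, taken over different times and conversions, read as an order in starting material of about 0.163, with wide scatter. I take that as the share of the turnover time that stretches as 1/[starting material]. No run separates the rest of the turnover time, so I guess that the rest stretches as 1/[second substrate], and I commit to about 0.837.

The forecast says 0.7, on the ground that the order can “only be bounded by chemistry”.

This flask gives 0.85.

    second complex → free enzyme + target (k = 3.00 min⁻¹)
    second substrate + loaded enzyme ⇌ second complex (K = 9.30 L mol⁻¹, k = 970 L mol⁻¹ min⁻¹)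
    second substrate + free enzyme → spent catalyst (k = 0.0770 L mol⁻¹ min⁻¹)
    starting material + free enzyme ⇌ first complex (K = 43.0 L mol⁻¹, k = 1400 L mol⁻¹ min⁻¹)
    first complex ⇌ loaded enzyme + first product (K = 0.0290 M, k = 80.0 min⁻¹)

The forward step from second complex to free enzyme and target has the rate constant 4300 d⁻¹, once per 0.333 min for that step taken alone, and this rate constant holds no [second substrate]. Set against the turnover time read from theta, that step is a share of 0.169; if it were the whole part that does not stretch, the stretching share would read 0.831. In gamma, the mean rate up to the first reading gives a turnover time of 1.62 min, and against it the same step reads as a share of 0.206.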